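4 questions stand on 3 set-ups of one charge.

in all of them: starting material 0.050 M
- spring: one stirred flow tank at steady state, fed with the mixture as stated, mean residence time 20.0 h
- winter: a closed flask charged with all of it at once and left for 4.0 h; time 4.0 h
- midnight: one stirred flow tank at steady state, fed with the mixture as stated, mean residence time 4.0 h

    starting material → intermediate (k1 = 0.0040 /min)
    intermediate → target (k2 = 0.013 /min)
    starting material → side product (k3 = 0.0044 /min)
    2 starting material → self-condensation product (k4 = 0.33 /M/min)
    starting material → decomposition product (k5 = 5.7 × 10⁻⁶ /min)
    starting material + target ⇌ idle adduct, settled at all times (K6 = 33 /M)

- percent here means starting material units held: one self-condensation product or idle adduct counts as two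
- what is said of target includes idle adduct
- a doubled species enters its step squared and goes two at a time
- the stated concentrations are those of everything mixed, before any reaction; amounts are the same in each set-up
- in an amount of target, one idle adduct counts as one target
- run time (winter): 4.0 h

1. the set-up with the highest amount of target at the outlet or at the end, in percent of the starting material put in ("none" if the first two lie within 2 percentage points) (spring / winter / midnight / none)
2. amount of target at the outlet or at the end, in percent of the starting material put in, spring
3. amount of target at the outlet or at the end, in percent of the starting material put in, winter
4. amount of target at the outlet or at the end, in percent of the starting material put in, midnight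

Free starting material leaves by first-order steps, whose constants sum to f, and by self-condensation, whose drain per unit of c(starting material) is b·c:

f = 0.00841 /min, b = 0.660 /M/min

The share sent toward target, the instantaneous selectivity, follows from these:

s(c) = 0.0040 /min / (f + b·c)

The two drains are equal at the crossover concentration:

c× = f/b = 0.0127 M

The adduct balance holds at each moment. Adduct counts as target, so this reckoning tracks the free species and sets aside the starting material that adduct takes.

The winter flask starts at 0.050 M, above c×. There c(starting material) falls at 0.124 M/h, with s at 9.66 %. Integrating the two drains puts the knee, where c reaches c×, at:

t = 0.924 h

Beyond it the curve flattens. At 4.0 h the winter curve reaches: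

c = 0.161 M min × f / (1 − 0.106) = 0.00151 M

By this reckoning, 18.0 % of the charge has by then gone toward intermediate. Intermediate trails the late decay of starting material, taken at rate f, so about 2.63 % is estimated to stand as intermediate, which leaves:

winter: 15.3 %

A tank sits at one point of s(c), set by its balance cA − c = τ·c·(f + b·c):

spring: c = 0.00359 M, target 32.4 %

midnight: c = 0.0106 M, target 15.5 %

Best by this reckoning: spring.

The forecast names spring, with 31.5 %, 15.9 % and 15 %, since the long tank “holds the starting material very dilute”. The winter number reckoned here lies below the forecast's.

The simulation gives spring, with 31.5 %, 15.4 % and 15.0 %.

The spring tank holds free starting material at 0.00349 M, under c×, where s is 37.3 %. Back-mixing and the longer stay are the main reason for its lead: with both taken away, spring target falls from 31.5 % to 15.4 %. The midnight tank reads 0.0103 M, also under c×, with s at 26.3 % and 4.82 % still standing as intermediate at its outlet.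

All constants are made up.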